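Everything rests on the cyclobutane of the target: its 1,3-carbons (the CH bearing the C(CH3)(CH2OAng) carbon, and the C–CH3 carbon) are spanned by the chain CH(OAng)–CH2–CH(OAc)–C(CH3)(CH2OAng), which makes a seven-membered ring. Cutting the bond from the ketone-side bridgehead CH to the first of these carbons, and the opposite bond from the C–CH3 carbon to the other bridgehead CH, opens both rings to one chain. Forward, a keteniminium ion from an acyclic α-methyl pyrrolidine amide adds across the nearer C=C of an (E)-1,3-diene, closing both rings and three stereocentres at once. The precursor carries one TBS ether and a silylene-tied 1,3-diol; the cyclohexenone is annulated afterwards.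

Key step: step 15

Remark (assumption on the chemistry): stereo-elements that are erased later are expected as mixtures and are left open in the SMILES (enol ether geometry of 22, carbinol centre of 24). The amide α-methyl centre, fixed as S by the aldol, is erased in step 15.

Step 1
Reactants: 1 1-methoxy-1,3-bis(trimethylsilyloxy)buta-1,3-diene; 2 trimethyl orthoformate
Product: 3 methyl 5,5-dimethoxy-3-oxopentanoate
Conditions: TiCl4, CH2Cl2, −78 °C; aq. NaHCO3
Reagents that add atoms: none
Why: Mukaiyama-type γ-alkylation, in which the dimethoxycarbenium ion released from the orthoester by TiCl4 is attacked by the terminal CH2 of the bis-silyl dienolate and work-up frees the β-keto ester.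

Step 2
Reactants: 3 methyl 5,5-dimethoxy-3-oxopentanoate
Product: 4 methyl (3R)-3-hydroxy-5,5-dimethoxypentanoate
Conditions: H2 (50 bar), RuCl2[(R)-BINAP] (cat.), MeOH, 50 °C
Reagents that add atoms: none
Why: Noyori asymmetric hydrogenation of the chelated β-keto ester; the (R)-BINAP complex should deliver hydrogen to the face that gives the 3R alcohol (the sense known for simple 3-oxo esters), and methanol keeps the dimethyl acetal intact.

Step 3
Reactants: 4 methyl (3R)-3-hydroxy-5,5-dimethoxypentanoate
Product: 5 methyl (2R,3R)-3-hydroxy-5,5-dimethoxy-2-methylpentanoate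
Conditions: LDA (2.2 equiv), THF, −78 → −20 °C; MeI, DMPU, −78 → 0 °C
Reagents that add atoms: iodomethane, CI
Why: Fráter–Seebach alkylation, in which the lithium-chelated alkoxide–enolate is methylated on the face away from the C3 side chain, giving the 2,3-anti ester.

Step 4
Reactants: 5 methyl (2R,3R)-3-hydroxy-5,5-dimethoxy-2-methylpentanoate
Product: 6 methyl (2R,3R)-2-[(benzyloxy)methyl]-3-hydroxy-5,5-dimethoxy-2-methylpentanoate
Conditions: LDA (2.5 equiv), THF, −78 → −10 °C; BnOCH2Cl, DMPU, −78 → −20 °C
Reagents that add atoms: benzyl chloromethyl ether, ClCOCc1ccccc1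
Why: Second Fráter–Seebach alkylation, in which the α-methyl enolate in the same chelate is attacked again anti to the side chain, so CH2OBn ends anti and CH3 syn to the hydroxyl and the quaternary centre is set from the carbinol centre.

Step 5
Reactants: 6 methyl (2R,3R)-2-[(benzyloxy)methyl]-3-hydroxy-5,5-dimethoxy-2-methylpentanoate
Product: 7 (2R,3R)-2-[(benzyloxy)methyl]-5,5-dimethoxy-2-methylpentane-1,3-diol
Conditions: LiAlH4, THF, 0 °C → rt
Reagents that add atoms: none
Why: Hydride reduction of the hindered ester to the primary alcohol; acetal and benzyl ether are inert and no stereocentre is touched.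

Step 6
Reactants: 7 (2R,3R)-2-[(benzyloxy)methyl]-5,5-dimethoxy-2-methylpentane-1,3-diol
Product: 8 (4R,5S)-5-[(benzyloxy)methyl]-2,2-di-tert-butyl-4-(2,2-dimethoxyethyl)-5-methyl-1,3,2-dioxasilinane
Conditions: t-Bu2Si(OTf)2, 2,6-lutidine, CH2Cl2, 0 °C
Reagents that add atoms: di-tert-butylsilyl bis(trifluoromethanesulfonate), CC(C)(C)[Si](OS(=O)(=O)C(F)(F)F)(OS(=O)(=O)C(F)(F)F)C(C)(C)C
Why: Cyclic silylene formation on the 1,3-diol under basic conditions that spare the dimethyl acetal; this ring is preferred to an acetal ring because its oxygens are poor donors and it resists triflic conditions, while it still ties the tether for step 15.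

Step 7
Reactants: 8 (4R,5S)-5-[(benzyloxy)methyl]-2,2-di-tert-butyl-4-(2,2-dimethoxyethyl)-5-methyl-1,3,2-dioxasilinane
Product: 9 [(4R,5S)-5-[(benzyloxy)methyl]-2,2-di-tert-butyl-5-methyl-1,3,2-dioxasilinan-4-yl]acetaldehyde
Conditions: PPTS, acetone/H2O, 50 °C
Reagents that add atoms: water, O
Why: Mild acid-catalysed acetal hydrolysis; the hindered dialkoxysilane ring and the benzyl ether should tolerate pyridinium tosylate.

Step 8
Reactants: 9 [(4R,5S)-5-[(benzyloxy)methyl]-2,2-di-tert-butyl-5-methyl-1,3,2-dioxasilinan-4-yl]acetaldehyde; 10 (4S)-4-benzyl-3-propanoyl-1,3-oxazolidin-2-one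
Product: 11 (4S)-4-benzyl-3-[(2S,3R)-4-{(4R,5S)-5-[(benzyloxy)methyl]-2,2-di-tert-butyl-5-methyl-1,3,2-dioxasilinan-4-yl}-3-hydroxy-2-methylbutanoyl]-1,3-oxazolidin-2-one
Conditions: 10, Bu2BOTf, i-Pr2NEt, CH2Cl2, 0 °C; then 9, −78 → 0 °C; pH 7 buffer, MeOH, H2O2
Reagents that add atoms: none
Why: Evans syn-aldol, in which the (Z)-boron enolate of 10 reacts through a closed chair transition state under control of the (S)-benzyl auxiliary, setting the carbinol centre as 3R (and the 2S methyl centre, erased later) irrespective of the β-silyloxy centre of 9.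

Step 9
Reactants: 11 aldol adduct
Product: 12 (2S,3R)-4-{(4R,5S)-5-[(benzyloxy)methyl]-2,2-di-tert-butyl-5-methyl-1,3,2-dioxasilinan-4-yl}-3-hydroxy-2-methyl-1-(pyrrolidin-1-yl)butan-1-one
Conditions: Me3Al, pyrrolidine, CH2Cl2, 0 °C → rt; Rochelle salt
Reagents that add atoms: pyrrolidine, C1CCNC1
Why: Aluminium-amide transamidation of the N-acyl oxazolidinone, in which Me2Al–pyrrolidide, held by the β-aluminium alkoxide, attacks the exocyclic carbonyl and releases the auxiliary without touching a stereocentre.

Step 10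
Reactants: 12 β-hydroxy pyrrolidine amide
Product: 13 (2S,3R)-4-{(4R,5S)-5-[(benzyloxy)methyl]-2,2-di-tert-butyl-5-methyl-1,3,2-dioxasilinan-4-yl}-3-[(tert-butyldimethylsilyl)oxy]-2-methyl-1-(pyrrolidin-1-yl)butan-1-one
Conditions: TBSOTf, 2,6-lutidine, CH2Cl2, 0 °C
Reagents that add atoms: tert-butyldimethylsilyl trifluoromethanesulfonate, CC(C)(C)[Si](C)(C)OS(=O)(=O)C(F)(F)F
Why: Silylation of the secondary alcohol with the silyl triflate, giving a bulky, weakly basic ether that cannot take part as a neighbouring group in step 15.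

Step 11
Reactants: 13 benzyl ether amide
Product: 14 (2S,3R)-3-[(tert-butyldimethylsilyl)oxy]-4-[(4R,5S)-2,2-di-tert-butyl-5-(hydroxymethyl)-5-methyl-1,3,2-dioxasilinan-4-yl]-2-methyl-1-(pyrrolidin-1-yl)butan-1-one
Conditions: H2 (1 atm), 10% Pd/C, EtOAc, rt
Reagents that add atoms: none
Why: Hydrogenolysis of the benzyl ether, run before any alkene is present; amide and silyl groups are inert.

Step 12
Reactants: 14 primary alcohol
Product: 15 (4R,5S)-5-formyl aldehyde (CH2OH of 14 oxidised to CHO)
Conditions: Dess–Martin periodinane, NaHCO3, CH2Cl2, rt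
Reagents that add atoms: none
Why: Dess–Martin oxidation to an aldehyde that has no α-hydrogen, so the quaternary centre cannot epimerise.

Step 13
Reactants: 16 3-chloro-2-methylprop-1-ene
Product: 17 (2-methylprop-2-en-1-yl)diphenylphosphine oxide
Conditions: Ph2POEt, neat, 120 °C (sealed tube)
Reagents that add atoms: ethyl diphenylphosphinite, CCOP(c1ccccc1)c1ccccc1
Why: Michaelis–Arbuzov reaction of the allylic chloride with the phosphinite, with loss of chloroethane, under base-free conditions that avoid alkene migration.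

Step 14
Reactants: 15 aldehyde; 17 (2-methylprop-2-en-1-yl)diphenylphosphine oxide
Product: 18 (2S,3R)-3-[(tert-butyldimethylsilyl)oxy]-4-{(4R,5S)-2,2-di-tert-butyl-5-methyl-5-[(1E)-3-methylbuta-1,3-dien-1-yl]-1,3,2-dioxasilinan-4-yl}-2-methyl-1-(pyrrolidin-1-yl)butan-1-one
Conditions: 17, n-BuLi, THF/HMPA, −78 °C; then 15, −78 °C → rt
Reagents that add atoms: none
Why: Horner–Wittig olefination, in which the lithiated allylphosphine oxide adds through its α-carbon in HMPA and the adduct loses lithium diphenylphosphinate in the flask to give the E-diene; the aldehyde cannot enolise and the amide α-CH is too weakly acidic to be touched.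

Step 15
Reactants: 18 dienyl pyrrolidine amide
Product: 21 silylene-protected 8-isopropenyl-1-methyl-2-silyloxybicyclo[4.1.1]octan-7-one, via keteniminium triflate 19 (not isolated), via cyclobutaniminium triflate 20 (not isolated)
Conditions: Tf2O (1.2 equiv), 2,6-di-tert-butyl-4-methylpyridine, ClCH2CH2Cl (0.005 M), −20 → 80 °C; then aq. NaHCO3, 40 °C
Reagents that add atoms: water, O
Why: Intramolecular keteniminium–alkene [2+2] cycloaddition: O-triflation of the amide and loss of TfOH to the hindered pyridine give keteniminium 19 (the α-methyl centre is erased), whose central carbon is attacked by the diene CH attached to the quaternary carbon, after which the enamine C–CH3 carbon bonds to the neighbouring carbon of the 2-methylallyl cation to give iminium 20, which water converts into ketone 21. The closest known reactions are the intramolecular cycloadditions of keteniminium salts and of ketenes with tethered alkenes and dienes that give bridged bicyclo[3.1.1]heptan-6-ones; the tether here is one atom longer. The seven-membered ring closes in a 7-exo mode (the attacked alkene carbon lies in the ring, its partner outside), and the four-membered ring by 4-exo collapse of the enamine on the proximal allyl carbon, the rest of the allyl unit staying outside as the isopropenyl group. Of the three new centres, the C–CH3 carbon and the CH next to the quaternary carbon are fixed relative to each other because the chain can only span cis-1,3 positions, the isopropenyl-bearing CH is set trans to the quaternary carbon by the E alkene, and the absolute sense follows from the alkene face attacked. The step needs that face selectivity and four- rather than six-membered collapse: the trans-fused silylene ring ties back the CH2O and O branches, so the keteniminium carbon should approach anti to the only free substituent (the quaternary methyl), and the s-trans diene should give a transoid allyl cation whose far end cannot reach the enamine carbon; hindered, weakly basic silyl ether oxygens and high dilution guard against cation capture and oligomerisation.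

Step 16
Reactants: 21 cyclobutanone
Product: 22 7-(methoxymethylidene) enol ether of 21 (mixture of alkene isomers)
Conditions: Ph3P(CH2OMe)Cl, KHMDS, THF, 0 °C; then 21, 0 → 50 °C
Reagents that add atoms: (methoxymethyl)triphenylphosphonium chloride, COC[P+](c1ccccc1)(c1ccccc1)c1ccccc1.[Cl-]
Why: Wittig methoxymethylenation of a strained cyclobutanone that cannot enolise (its only α-hydrogen sits on a bridgehead, Bredt's rule), so the basic ylide can only add to the carbonyl.

Step 17
Reactants: 22 enol ether
Product: 23 7-carbaldehyde (formyl group syn to the isopropenyl group)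
Conditions: PPTS, THF/H2O, 40 °C
Reagents that add atoms: water, O
Why: Acid-catalysed enol ether hydrolysis, in which protonation of the ring carbon should come from the face away from the 1,3-related isopropenyl group (the usual trajectory on a 3-substituted cyclobutane), placing the formyl group syn to it; because this CH is α to the aldehyde, a mis-set centre can be equilibrated through the enol with DBU.

Step 18
Reactants: 23 aldehyde
Product: 24 homoallylic alcohol with the new six-membered ring (exocyclic methylene; carbinol centre open)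
Conditions: Me2AlCl (2 equiv), CH2Cl2, −78 → −20 °C
Reagents that add atoms: none
Why: Lewis-acid carbonyl-ene cyclisation, in which the aluminium-bound aldehyde, held 1,3-syn to the isopropenyl group on the four-membered ring, is attacked by the alkene CH2 terminus while a methyl hydrogen moves to oxygen through a six-membered transition state; the carbinol centre is removed in step 19.

Step 19
Reactants: 24 homoallylic alcohol
Product: 26 conjugated enone (silylene-protected TBS ether), via β,γ-unsaturated ketone 25 (not isolated)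
Conditions: Dess–Martin periodinane, NaHCO3, CH2Cl2, rt; then DBU (5 equiv), rt
Reagents that add atoms: none
Why: Dess–Martin oxidation followed by base-mediated alkene isomerisation through the dienolate to the endocyclic trisubstituted enone; the other α-carbon is a bridgehead and cannot enolise, so no centre is at risk.

Step 20
Reactants: 26 conjugated enone
Product: 27 enone diol (primary CH2OH and secondary OH free; TBS ether kept)
Conditions: HF·pyridine, pyridine, THF, 0 °C
Reagents that add atoms: none
Why: Fluoride cleavage of the cyclic dialkoxysilane, expected to be much faster than cleavage of the secondary TBS ether that is flanked by a quaternary carbon.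

Step 21
Reactants: 27 enone diol
Product: 28 primary angelate (secondary OH free)
Conditions: angelic acid, 2,4,6-trichlorobenzoyl chloride, Et3N, toluene, rt; then 27, rt
Reagents that add atoms: angelic acid ((Z)-2-methylbut-2-enoic acid), C/C=C(/C)C(O)=O
Why: Yamaguchi esterification through the mixed anhydride, which transfers the angeloyl group without Z-to-E isomerisation; the primary alcohol should react ahead of the secondary alcohol next to the quaternary carbon.

Step 22
Reactants: 28 primary angelate
Product: 29 angelate acetate (TBS ether kept)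
Conditions: Ac2O, pyridine, DMAP (cat.), CH2Cl2, rt
Reagents that add atoms: acetic anhydride, CC(=O)OC(C)=O
Why: DMAP-catalysed acetylation of the remaining secondary alcohol.

Step 23
Reactants: 29 angelate acetate silyl ether
Product: 30 angelate acetate with the free secondary alcohol
Conditions: HF·pyridine, THF, rt → 40 °C
Reagents that add atoms: none
Why: Acidic fluoride desilylation of the hindered TBS ether; the non-basic medium should spare both esters and the enone and should not promote acyl migration.

Step 24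
Reactants: 30 secondary alcohol
Product: 31 CNP0364726.1
Conditions: angelic acid, 2,4,6-trichlorobenzoyl chloride, Et3N, toluene, rt; then 30, 80 °C
Reagents that add atoms: angelic acid ((Z)-2-methylbut-2-enoic acid), C/C=C(/C)C(O)=O
Why: Yamaguchi esterification of the hindered secondary alcohol with the preformed mixed anhydride, the method of choice for angelates of hindered alcohols because the Z geometry is retained.

Compound list
1 | 1-methoxy-1,3-bis(trimethylsilyloxy)buta-1,3-diene | COC(O[Si](C)(C)C)=CC(=C)O[Si](C)(C)C | starting material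
2 | trimethyl orthoformate | COC(OC)OC | starting material
3 | methyl 5,5-dimethoxy-3-oxopentanoate | COC(=O)CC(=O)CC(OC)OC | intermediate
4 | methyl (3R)-3-hydroxy-5,5-dimethoxypentanoate | COC(=O)C[C@H](O)CC(OC)OC | intermediate
5 | methyl (2R,3R)-3-hydroxy-5,5-dimethoxy-2-methylpentanoate | COC(=O)[C@H](C)[C@H](O)CC(OC)OC | intermediate
6 | methyl (2R,3R)-2-[(benzyloxy)methyl]-3-hydroxy-5,5-dimethoxy-2-methylpentanoate | COC(=O)[C@](C)(COCc1ccccc1)[C@H](O)CC(OC)OC | intermediate
7 | (2R,3R)-2-[(benzyloxy)methyl]-5,5-dimethoxy-2-methylpentane-1,3-diol | OC[C@](C)(COCc1ccccc1)[C@H](O)CC(OC)OC | intermediate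
8 | (4R,5S)-5-[(benzyloxy)methyl]-2,2-di-tert-butyl-4-(2,2-dimethoxyethyl)-5-methyl-1,3,2-dioxasilinane | CC(C)(C)[Si]1(C(C)(C)C)OC[C@](C)(COCc2ccccc2)[C@@H](CC(OC)OC)O1 | intermediate
9 | [(4R,5S)-5-[(benzyloxy)methyl]-2,2-di-tert-butyl-5-methyl-1,3,2-dioxasilinan-4-yl]acetaldehyde | CC(C)(C)[Si]1(C(C)(C)C)OC[C@](C)(COCc2ccccc2)[C@@H](CC=O)O1 | intermediate
10 | (4S)-4-benzyl-3-propanoyl-1,3-oxazolidin-2-one | CCC(=O)N1[C@@H](Cc2ccccc2)COC1=O | starting material
11 | (4S)-4-benzyl-3-[(2S,3R)-4-{(4R,5S)-5-[(benzyloxy)methyl]-2,2-di-tert-butyl-5-methyl-1,3,2-dioxasilinan-4-yl}-3-hydroxy-2-methylbutanoyl]-1,3-oxazolidin-2-one | CC(C)(C)[Si]1(C(C)(C)C)OC[C@](C)(COCc2ccccc2)[C@@H](C[C@@H](O)[C@H](C)C(=O)N2[C@@H](Cc3ccccc3)COC2=O)O1 | intermediate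
12 | (2S,3R)-4-{(4R,5S)-5-[(benzyloxy)methyl]-2,2-di-tert-butyl-5-methyl-1,3,2-dioxasilinan-4-yl}-3-hydroxy-2-methyl-1-(pyrrolidin-1-yl)butan-1-one | CC(C)(C)[Si]1(C(C)(C)C)OC[C@](C)(COCc2ccccc2)[C@@H](C[C@@H](O)[C@H](C)C(=O)N2CCCC2)O1 | intermediate
13 | TBS ether of 12 (3-[(tert-butyldimethylsilyl)oxy]) | CC(C)(C)[Si]1(C(C)(C)C)OC[C@](C)(COCc2ccccc2)[C@@H](C[C@@H](O[Si](C)(C)C(C)(C)C)[C@H](C)C(=O)N2CCCC2)O1 | intermediate
14 | primary alcohol (5-hydroxymethyl; benzyl removed from 13) | CC(C)(C)[Si]1(C(C)(C)C)OC[C@](C)(CO)[C@@H](C[C@@H](O[Si](C)(C)C(C)(C)C)[C@H](C)C(=O)N2CCCC2)O1 | intermediate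
15 | aldehyde (5-formyl analogue of 14) | CC(C)(C)[Si]1(C(C)(C)C)OC[C@](C)(C=O)[C@@H](C[C@@H](O[Si](C)(C)C(C)(C)C)[C@H](C)C(=O)N2CCCC2)O1 | intermediate
16 | 3-chloro-2-methylprop-1-ene | CC(=C)CCl | starting material
17 | (2-methylprop-2-en-1-yl)diphenylphosphine oxide | CC(=C)CP(=O)(c1ccccc1)c1ccccc1 | intermediate
18 | (2S,3R)-3-[(tert-butyldimethylsilyl)oxy]-4-{(4R,5S)-2,2-di-tert-butyl-5-methyl-5-[(1E)-3-methylbuta-1,3-dien-1-yl]-1,3,2-dioxasilinan-4-yl}-2-methyl-1-(pyrrolidin-1-yl)butan-1-one | CC(C)(C)[Si]1(C(C)(C)C)OC[C@](C)(/C=C/C(C)=C)[C@@H](C[C@@H](O[Si](C)(C)C(C)(C)C)[C@H](C)C(=O)N2CCCC2)O1 | intermediate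
19 | keteniminium triflate from 18 | CC(C)(C)[Si]1(C(C)(C)C)OC[C@](C)(/C=C/C(C)=C)[C@@H](C[C@@H](O[Si](C)(C)C(C)(C)C)C(C)=C=[N+]2CCCC2)O1.[O-]S(=O)(=O)C(F)(F)F | intermediate
20 | cyclobutaniminium triflate (pyrrolidinium ylidene at C7 of the bicyclo[4.1.1]octane) | CC(C)(C)[Si]1(C(C)(C)C)OC[C@]2(C)[C@@H]3C(=[N+]4CCCC4)[C@](C)([C@H](O[Si](C)(C)C(C)(C)C)C[C@H]2O1)[C@H]3C(C)=C.[O-]S(=O)(=O)C(F)(F)F | intermediate
21 | cyclobutanone: bicyclo[4.1.1]octan-7-one with 1-CH3, 2-OTBS, 8-isopropenyl (anti to the four-carbon bridge) and the 4,5-fused di-tert-butyldioxasilinane (5-CH3) | CC(C)(C)[Si]1(C(C)(C)C)OC[C@]2(C)[C@@H]3C(=O)[C@](C)([C@H](O[Si](C)(C)C(C)(C)C)C[C@H]2O1)[C@H]3C(C)=C | intermediate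
22 | 7-(methoxymethylidene) enol ether of 21 | CC(C)(C)[Si]1(C(C)(C)C)OC[C@]2(C)[C@@H]3C(=COC)[C@](C)([C@H](O[Si](C)(C)C(C)(C)C)C[C@H]2O1)[C@H]3C(C)=C | intermediate
23 | 7-carbaldehyde (CHO syn to isopropenyl) | CC(C)(C)[Si]1(C(C)(C)C)OC[C@]2(C)[C@@H]3[C@@H](C=O)[C@](C)([C@H](O[Si](C)(C)C(C)(C)C)C[C@H]2O1)[C@H]3C(C)=C | intermediate
24 | homoallylic alcohol (six-membered ring closed, exocyclic methylene) | CC(C)(C)[Si]1(C(C)(C)C)OC[C@]2(C)[C@@H]3[C@H]4C(O)CC(=C)[C@@H]3[C@@]4(C)[C@H](O[Si](C)(C)C(C)(C)C)C[C@H]2O1 | intermediate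
25 | β,γ-unsaturated ketone | CC(C)(C)[Si]1(C(C)(C)C)OC[C@]2(C)[C@@H]3[C@H]4C(=O)CC(=C)[C@@H]3[C@@]4(C)[C@H](O[Si](C)(C)C(C)(C)C)C[C@H]2O1 | intermediate
26 | conjugated enone (silylene, TBS) | CC(C)(C)[Si]1(C(C)(C)C)OC[C@]2(C)[C@@H]3[C@H]4C(=O)C=C(C)[C@@H]3[C@@]4(C)[C@H](O[Si](C)(C)C(C)(C)C)C[C@H]2O1 | intermediate
27 | enone diol (TBS ether) | OC[C@]1(C)[C@@H]2[C@H]3C(=O)C=C(C)[C@@H]2[C@@]3(C)[C@H](O[Si](C)(C)C(C)(C)C)C[C@H]1O | intermediate
28 | primary angelate (TBS ether, free secondary OH) | C/C=C(/C)C(=O)OC[C@]1(C)[C@@H]2[C@H]3C(=O)C=C(C)[C@@H]2[C@@]3(C)[C@H](O[Si](C)(C)C(C)(C)C)C[C@H]1O | intermediate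
29 | angelate acetate (TBS ether) | C/C=C(/C)C(=O)OC[C@]1(C)[C@@H]2[C@H]3C(=O)C=C(C)[C@@H]2[C@@]3(C)[C@H](O[Si](C)(C)C(C)(C)C)C[C@H]1OC(C)=O | intermediate
30 | angelate acetate with free secondary alcohol | C/C=C(/C)C(=O)OC[C@]1(C)[C@@H]2[C@H]3C(=O)C=C(C)[C@@H]2[C@@]3(C)[C@H](O)C[C@H]1OC(C)=O | intermediate
31 | CNP0364726.1 | C/C=C(/C)C(=O)OC[C@]1(C)[C@@H]2[C@H]3C(=O)C=C(C)[C@@H]2[C@@]3(C)[C@H](OC(=O)/C(C)=C\C)C[C@H]1OC(C)=O | target

Total step count: 24. Longest linear sequence: 23 (steps 1–12 and 14–24; step 13 makes the olefination reagent).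

Steps most likely to fail

1. Step 15. What may go wrong: closure of the seven-membered ring may lose to oligomerisation or to capture of the keteniminium or allyl cation by a silyl ether oxygen; the cation may collapse at its far end to a six-membered ring; or the other alkene face may be attacked. Fallback (a neutral ketene in place of the cation), setting out from 11 and returning at 21: LiOH/H2O2 would remove the auxiliary from 11 to give the β-hydroxy acid F1. TBSOTf/2,6-lutidine followed by K2CO3/MeOH (to cleave the silyl ester) would give the silyl ether acid F2. Hydrogenolysis (H2, Pd/C) would give the hydroxy acid F3, and Dess–Martin oxidation the aldehyde acid F4. Horner–Wittig reaction with excess lithiated 17 would give the dienyl acid F5. 1-Chloro-N,N,2-trimethylprop-1-en-1-amine would convert this into the acid chloride F6. i-Pr2NEt in refluxing toluene at high dilution would then generate the methylketene F7, whose thermal [2+2] addition to the diene, with the regiochemistry usual for ketene–diene additions and no free cation, should close to 21.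

2. Step 18. What may go wrong: the formyl group may settle on the ring face away from the isopropenyl group and not epimerise under the Lewis acid, or methyl transfer from aluminium to the aldehyde may outrun the strained closure. Fallback (metathesis in place of the ene reaction), setting out from 23 and returning at 26: vinylmagnesium bromide would add to 23 to give the allylic alcohol F8. Dess–Martin oxidation would give the vinyl ketone F9, whose α-centre equilibrates readily with mild base. Ring-closing metathesis with the second-generation Hoveyda–Grubbs catalyst (toluene, 80 °C) between the vinyl ketone and the isopropenyl group would then close the trisubstituted enone 26 directly.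

3. Step 16. What may go wrong: the bulky ylide may fail to add to a carbonyl flanked by a quaternary carbon and a branched CH. Fallback (Peterson olefination with a smaller nucleophile), setting out from 21 and returning at 22: lithiated (methoxymethyl)trimethylsilane (from Me3SiCH2OMe and s-BuLi, THF, −78 → −25 °C) would add to 21 to give the β-hydroxy silane F10, and KH in THF would eliminate potassium trimethylsilanolate to give 22.

Further compounds
F1 | step 15 | (2S,3R)-4-{(4R,5S)-5-[(benzyloxy)methyl]-2,2-di-tert-butyl-5-methyl-1,3,2-dioxasilinan-4-yl}-3-hydroxy-2-methylbutanoic acid | CC(C)(C)[Si]1(C(C)(C)C)OC[C@](C)(COCc2ccccc2)[C@@H](C[C@@H](O)[C@H](C)C(O)=O)O1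
F2 | step 15 | 3-O-TBS ether of F1 | CC(C)(C)[Si]1(C(C)(C)C)OC[C@](C)(COCc2ccccc2)[C@@H](C[C@@H](O[Si](C)(C)C(C)(C)C)[C@H](C)C(O)=O)O1
F3 | step 15 | debenzylated hydroxy acid | CC(C)(C)[Si]1(C(C)(C)C)OC[C@](C)(CO)[C@@H](C[C@@H](O[Si](C)(C)C(C)(C)C)[C@H](C)C(O)=O)O1
F4 | step 15 | aldehyde acid | CC(C)(C)[Si]1(C(C)(C)C)OC[C@](C)(C=O)[C@@H](C[C@@H](O[Si](C)(C)C(C)(C)C)[C@H](C)C(O)=O)O1
F5 | step 15 | (E)-dienyl acid | CC(C)(C)[Si]1(C(C)(C)C)OC[C@](C)(/C=C/C(C)=C)[C@@H](C[C@@H](O[Si](C)(C)C(C)(C)C)[C@H](C)C(O)=O)O1
F6 | step 15 | (E)-dienyl acid chloride | CC(C)(C)[Si]1(C(C)(C)C)OC[C@](C)(/C=C/C(C)=C)[C@@H](C[C@@H](O[Si](C)(C)C(C)(C)C)[C@H](C)C(Cl)=O)O1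
F7 | step 15 | dienyl methylketene | CC(C)(C)[Si]1(C(C)(C)C)OC[C@](C)(/C=C/C(C)=C)[C@@H](C[C@@H](O[Si](C)(C)C(C)(C)C)C(C)=C=O)O1
F8 | step 18 | allylic alcohol from 23 (vinyl carbinol, carbinol centre open) | CC(C)(C)[Si]1(C(C)(C)C)OC[C@]2(C)[C@@H]3[C@@H](C(O)C=C)[C@](C)([C@H](O[Si](C)(C)C(C)(C)C)C[C@H]2O1)[C@H]3C(C)=C
F9 | step 18 | vinyl ketone | CC(C)(C)[Si]1(C(C)(C)C)OC[C@]2(C)[C@@H]3[C@@H](C(=O)C=C)[C@](C)([C@H](O[Si](C)(C)C(C)(C)C)C[C@H]2O1)[C@H]3C(C)=C
F10 | step 16 | β-hydroxy α-methoxy silane adduct of 21 (new centres open) | CC(C)(C)[Si]1(C(C)(C)C)OC[C@]2(C)[C@@H]3C(O)(C(OC)[Si](C)(C)C)[C@](C)([C@H](O[Si](C)(C)C(C)(C)C)C[C@H]2O1)[C@H]3C(C)=C
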